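**Plan**
Retrosynthesis: the C8 glycidate ester and the butenolide (O6–C12 ester, C7=C11 by metathesis) are cut first; both epoxides go back to an E,E-cyclodeca-1(10),4-diene; C2–C3 is then cut with re-formation of C5–C10 (retro-oxy-Cope) to a six-membered ring, from which isopropenyl (C5–C4), methyl and vinyl (both on C10) are removed.
Forward: ring C5–C10 is made first from methyl α-D-glucopyranoside (Ferrier carbocyclisation), C10 and C5 are substituted, the six-membered ring is expanded to the ten-membered ring, the epoxides are added, and the butenolide is closed last.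
Enabling feature: the ten-membered ring holds C1=C10 and C4=C5 (the later trans-epoxides) linked by the C2–C3 bridge, the 1,5-diene that a [3,3] shift across a C5–C10 bond leaves behind; C5 carries only H in the target, so the oxygen that drives the shift can leave as an enol triflate.
Stereochemistry: C6, C7, C8 are C4, C3, C2 of D-glucose; C10 (axial methylation) and C5 (chelated addition) only place vinyl and isopropenyl trans so that both ring alkenes form E; the four epoxide centres come from peripheral attack on that diene; the side-chain centre comes from methyl (S)-2-methylglycidate.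

Key step: step 13

Remark: carbocyclic intermediates carry the germacrane locants their carbons keep to the end (C5 = glucose C5, C6/C7/C8 = glucose C4/C3/C2, C9 = glucose C1, C10 = glucose C6); α/β follow the usual germacranolide drawing (O6 and O8 α, O7 β); PMB = 4-methoxybenzyl, TES = triethylsilyl, TBS = tert-butyldimethylsilyl; the Ferrier product is written as its expected major 9-epimer.

Step 1
Reactants: 1 methyl α-D-glucopyranoside
Product: 2 methyl 4,6-O-[(R)-4-methoxybenzylidene]-α-D-glucopyranoside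
Conditions: 4-MeOC6H4CH(OMe)2, camphorsulfonic acid (cat.), DMF, 60 °C, reduced pressure
Reagents that add atoms: 4-methoxybenzaldehyde dimethyl acetal, COc1ccc(C(OC)OC)cc1
Why: Acid-catalysed transacetalisation should give the thermodynamically preferred trans-fused six-membered 4,6-acetal with the aryl group equatorial, leaving O2 and O3 free.

Step 2
Reactants: 2 methyl 4,6-O-(4-methoxybenzylidene)-α-D-glucopyranoside
Product: 3 methyl 2-O-TBS-4,6-O-(4-methoxybenzylidene)-α-D-glucopyranoside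
Conditions: TBSCl (1.1 equiv), imidazole, DMF, 0 → 23 °C
Reagents that add atoms: tert-butyldimethylsilyl chloride, CC(C)(C)[Si](C)(C)Cl
Why: Regioselective silylation, since in 4,6-O-arylidene α-glucosides the O2 hydroxyl (hydrogen-bonded to the cis anomeric methoxy group and less hindered than O3 next to the acetal) reacts first with one equivalent of silyl chloride.

Step 3
Reactants: 3 methyl 2-O-TBS-4,6-O-(4-methoxybenzylidene)-α-D-glucopyranoside
Product: 4 methyl 2-O-TBS-3-O-TES-4,6-O-(4-methoxybenzylidene)-α-D-glucopyranoside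
Conditions: Et3SiOTf, 2,6-lutidine, CH2Cl2, −78 → 0 °C
Reagents that add atoms: triethylsilyl trifluoromethanesulfonate, CC[Si](CC)(CC)OS(=O)(=O)C(F)(F)F
Why: Silyl triflate silylation of the remaining hindered secondary alcohol, buffered by lutidine so that the acetal survives.

Step 4
Reactants: 4 methyl 2-O-TBS-3-O-TES-4,6-O-(4-methoxybenzylidene)-α-D-glucopyranoside
Product: 5 methyl 2-O-TBS-3-O-TES-4-O-PMB-α-D-glucopyranoside
Conditions: iBu2AlH, toluene/CH2Cl2, −40 → 0 °C
Reagents that add atoms: none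
Why: Regioselective reductive opening of the arylidene acetal, in which the aluminium hydride binds the less hindered O6, the C–O6 bond ionises and hydride reduces the oxocarbenium ion, so the PMB ether stays on O4 and the primary alcohol is freed.

Step 5
Reactants: 5 methyl 2-O-TBS-3-O-TES-4-O-PMB-α-D-glucopyranoside
Product: 6 methyl 6-deoxy-6-iodo-2-O-TBS-3-O-TES-4-O-PMB-α-D-glucopyranoside
Conditions: I2, PPh3, imidazole, toluene, 60 °C
Reagents that add atoms: iodine, [I][I]
Why: Appel-type iodination of the primary alcohol through its alkoxyphosphonium salt (SN2 at C6 of the sugar).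

Step 6
Reactants: 6 methyl 6-deoxy-6-iodo-2-O-TBS-3-O-TES-4-O-PMB-α-D-glucopyranoside
Product: 7 methyl 6-deoxy-2-O-TBS-3-O-TES-4-O-PMB-α-D-xylo-hex-5-enopyranoside
Conditions: tBuOK, THF, 0 → 23 °C
Reagents that add atoms: none
Why: E2 dehydroiodination gives the exocyclic enol ether; with no free hydroxyl present the silyl ethers cannot migrate.

Step 7
Reactants: 7 methyl 6-deoxy-2-O-TBS-3-O-TES-4-O-PMB-α-D-xylo-hex-5-enopyranoside
Product: 8 9α-hydroxy-6α-PMB-oxy-7β-TES-oxy-8α-TBS-oxy-cyclohexan-5-one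
Conditions: Hg(OCOCF3)2 (10 mol%), acetone/H2O 4:1, 23 °C
Reagents that add atoms: water, O
Why: Ferrier carbocyclisation (oxymercuration of the enol ether, loss of methanol to a mercurated 5-keto aldehyde, intramolecular aldol closure) gives the six-membered ring with C2–C4 of glucose carried over unchanged as C8, C7 and C6; the new carbinol centre is lost in the next step.

Step 8
Reactants: 8 9α-hydroxy-6α-PMB-oxy-7β-TES-oxy-8α-TBS-oxy-cyclohexan-5-one
Product: 10 6α-PMB-oxy-7β-TES-oxy-8α-TBS-oxy-cyclohex-9-en-5-one, via 9-O-mesylate 9 (not isolated)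
Conditions: MsCl, Et3N, CH2Cl2, 0 → 23 °C
Reagents that add atoms: none
Why: Mesylation followed by E1cB elimination gives the conjugated enone from either 9-epimer.

Step 9
Reactants: 10 6α-PMB-oxy-7β-TES-oxy-8α-TBS-oxy-cyclohex-9-en-5-one
Product: 11 10-iodo-6α-PMB-oxy-7β-TES-oxy-8α-TBS-oxy-cyclohex-9-en-5-one
Conditions: I2, pyridine, CH2Cl2, 0 → 23 °C
Reagents that add atoms: iodine, [I][I]
Why: α-Iodination of a β-unsubstituted cyclohexenone by conjugate addition of pyridine, iodination of the enolate and elimination (Baylis–Hillman-type addition–elimination).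

Step 10
Reactants: 11 10-iodo enone; 12 tributyl(vinyl)stannane
Product: 13 10-vinyl-6α-PMB-oxy-7β-TES-oxy-8α-TBS-oxy-cyclohex-9-en-5-one
Conditions: Pd2(dba)3 (5 mol%), AsPh3 (20 mol%), NMP, 23 °C
Reagents that add atoms: none
Why: Stille coupling of an α-iodoenone, fast at room temperature under neutral conditions with the weakly bound arsine ligand; the cross-conjugated dienone is used at once to avoid Diels–Alder dimerisation.

Step 11
Reactants: 13 10-vinyl enone
Product: 15 10β-methyl-10α-vinyl-6α-PMB-oxy-7β-TES-oxy-8α-TBS-oxy-cyclohexan-5-one, via lithium dienolate 14 (not isolated)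
Conditions: LiBH(sBu)3 (1.05 equiv), THF, −78 °C; then MeI (excess), DMPU, −78 → −30 °C
Reagents that add atoms: iodomethane, IC
Why: Conjugate hydride reduction of the β-unsubstituted enone gives the C5–C10 dienolate regiospecifically (no enolate toward C6, hence no β-elimination of O7), and reductive alkylation at its α-carbon follows, MeI entering axially on the β-face through a chair-like transition state that keeps O6, O7 and O8 equatorial, which sets C10 with methyl β (trans to O8) and vinyl α and equatorial.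

Step 12
Reactants: 15 10β-methyl-10α-vinyl ketone; 16 isopropenylmagnesium bromide
Product: 17 5β-isopropenyl-10β-methyl-10α-vinyl-6α-PMB-oxy-7β-TES-oxy-8α-TBS-oxy-cyclohexan-5α-ol
Conditions: CeCl3 (anhydrous, 1.5 equiv), THF, −78 °C; aq. NH4Cl
Reagents that add atoms: none
Why: Organocerium 1,2-addition (which suppresses enolisation toward C6), in which cerium bridges the carbonyl and the equatorial O6 PMB ether and isopropenyl is delivered along the equatorial trajectory, trans to O6 and trans to the C10 vinyl group, to give the axial 5α-alcohol; any 5-epimer is removed by chromatography.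

Step 13
Reactants: 17 trans-1-isopropenyl-2-methyl-2-vinylcyclohexanol (5α-ol)
Product: 20 (1(10)E)-4,10-dimethyl-6α-PMB-oxy-7β-TES-oxy-8α-TBS-oxy-cyclodeca-1(10),4-dien-5-yl triflate with C3 trans to C6, via potassium alkoxide 18 (not isolated), via ten-membered potassium enolate 19 (not isolated)
Conditions: KN(SiMe3)2 (1.1 equiv), 18-crown-6 (1.2 equiv), THF, 0 → 23 °C; then PhNTf2 (1.3 equiv), −78 → 0 °C
Reagents that add atoms: N-phenylbis(trifluoromethanesulfonimide), O=S(=O)(N(c1ccccc1)S(=O)(=O)C(F)(F)F)C(F)(F)F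
Why: Deprotonation gives alkoxide 18, whose charge-accelerated [3,3]-sigmatropic shift (anionic oxy-Cope rearrangement, the known ring expansion of 1,2-dialkenylcyclohexanols to cyclodec-5-enone enolates) joins C2 to C3 while C5–C10 breaks. The ten-membered ring is thus formed by pericyclic four-carbon ring expansion of the six-membered ring through a chair transition state, not by end-to-end cyclisation. No stereocentre is created: C5 and C10 are lost and C6, C7, C8 are untouched. The step needs E geometry in both new ring double bonds, which the trans, diequatorial alkenyl groups secure, since with O6, O7 and O8 also equatorial C9 and C6 sit pseudo-equatorial on the pericyclic chair and give the 1(10)E alkene and the enolate with C3 trans to C6. PhNTf2 added cold sulfonylates enolate 19 on oxygen before proton transfer can move or isomerise it, fixing C4=C5 as the enol triflate. 18-Crown-6 frees the alkoxide from potassium so that the shift runs near room temperature, well below the temperature at which the neutral Cope equilibrium would favour the six-membered ring.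

Step 14
Reactants: 20 ten-membered enol triflate
Product: 21 (1(10)E,4E)-4,10-dimethyl-6α-PMB-oxy-7β-TES-oxy-8α-TBS-oxy-cyclodeca-1(10),4-diene
Conditions: Pd(OAc)2 (5 mol%), PPh3 (10 mol%), Bu3N, HCO2H, DMF, 50 °C
Reagents that add atoms: none
Why: Palladium-catalysed formate reduction of an enol triflate (oxidative addition, formate exchange, loss of CO2, C–H reductive elimination) replaces the triflate by hydrogen with retention of alkene geometry, at a temperature below that of the neutral Cope rearrangement.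

Step 15
Reactants: 21 E,E-diene
Product: 22 1β,10α:4α,5β-diepoxy-4,10-dimethyl-6α-PMB-oxy-7β-TES-oxy-8α-TBS-oxy-cyclodecane
Conditions: mCPBA (2.4 equiv), NaHCO3, CH2Cl2, 0 °C
Reagents that add atoms: 3-chloroperoxybenzoic acid, OOC(=O)c1cccc(Cl)c1
Why: Prilezhaev epoxidation of the two strained trisubstituted E-alkenes, each from its exposed outer face in the crossed conformation that keeps O6, O7 and O8 equatorial and both methyl groups on the β-face, should give the (1R,10R,4R,5R) arrangement; each epoxide is trans because each alkene is E.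

Step 16
Reactants: 22 bis-epoxide
Product: 23 1β,10α:4α,5β-diepoxy-6α-PMB-oxy-8α-TBS-oxy-4,10-dimethylcyclodecan-7β-ol
Conditions: HF·pyridine, pyridine, THF, 0 °C
Reagents that add atoms: none
Why: Selective desilylation, the triethylsilyl ether being cleaved by pyridine-buffered HF·pyridine far faster than the tert-butyldimethylsilyl ether while the buffered medium spares the epoxides.

Step 17
Reactants: 23 7β-alcohol
Product: 24 1β,10α:4α,5β-diepoxy-6α-PMB-oxy-8α-TBS-oxy-4,10-dimethylcyclodecan-7-one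
Conditions: Dess–Martin periodinane, NaHCO3, CH2Cl2, 23 °C
Reagents that add atoms: none
Why: Dess–Martin oxidation of the hindered secondary alcohol under buffered, non-basic conditions, so that the ketone cannot enolise toward C6 and open the 4,5-epoxide.

Step 18
Reactants: 24 7-ketone
Product: 25 1β,10α:4α,5β-diepoxy-7-methylene-6α-PMB-oxy-8α-TBS-oxy-4,10-dimethylcyclodecane
Conditions: Cp2TiMe2, toluene/THF, 65 °C, dark
Reagents that add atoms: dimethyltitanocene, C[Ti](C)(C1C=CC=C1)C1C=CC=C1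
Why: Petasis methylenation, in which the titanocene methylidene formed on heating is non-basic and only weakly Lewis acidic, so the hindered α,α′-dioxygenated ketone should be converted to the exocyclic alkene without enolisation or epoxide opening.

Step 19
Reactants: 25 7-methylene compound
Product: 26 1β,10α:4α,5β-diepoxy-7-methylene-6α-PMB-oxy-4,10-dimethylcyclodecan-8α-ol
Conditions: Bu4NF, THF, 0 → 23 °C
Reagents that add atoms: none
Why: Fluoride-induced cleavage of the silyl ether at a stage that holds no carbonyl or ester and hence no base-sensitive group.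

Step 20
Reactants: 27 methyl (S)-2-methylglycidate
Product: 28 (S)-2-methylglycidic acid
Conditions: LiOH, THF/H2O, 0 °C; then cold dilute HCl to pH 3, extraction
Reagents that add atoms: lithium hydroxide, [Li+].[OH-]
Why: Ester saponification by acyl–oxygen cleavage leaves the quaternary epoxide stereocentre untouched; the acid is used at once.

Step 21
Reactants: 26 8α-alcohol; 28 (S)-2-methylglycidic acid
Product: 29 8α-[(S)-2-methyloxirane-2-carbonyloxy]-1β,10α:4α,5β-diepoxy-7-methylene-6α-PMB-oxy-4,10-dimethylcyclodecane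
Conditions: DCC, DMAP (cat.), CH2Cl2, 0 → 23 °C
Reagents that add atoms: none
Why: Steglich esterification of the secondary allylic alcohol with retention at C8 and at the acid stereocentre.

Step 22
Reactants: 29 8α-glycidate 6α-PMB ether
Product: 30 8α-[(S)-2-methyloxirane-2-carbonyloxy]-1β,10α:4α,5β-diepoxy-7-methylene-4,10-dimethylcyclodecan-6α-ol
Conditions: DDQ, CH2Cl2/pH 7 phosphate buffer, 0 °C
Reagents that add atoms: none
Why: Oxidative cleavage of the 4-methoxybenzyl ether by DDQ (hydride abstraction, hydrolysis of the oxocarbenium ion) at neutral pH, which the epoxides, the ester and the alkene tolerate.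

Step 23
Reactants: 31 2-(bromomethyl)acrylic acid
Product: 32 2-(acetoxymethyl)acrylic acid
Conditions: KOAc (3 equiv), AcOH, 70 °C
Reagents that add atoms: potassium acetate, CC(=O)[O-].[K+]
Why: Allylic substitution of bromide by acetate (SN2 or SN2′, which give the same product).

Step 24
Reactants: 30 6α-alcohol; 32 2-(acetoxymethyl)acrylic acid
Product: 33 6α-[2-(acetoxymethyl)acryloyloxy]-8α-[(S)-2-methyloxirane-2-carbonyloxy]-1β,10α:4α,5β-diepoxy-7-methylene-4,10-dimethylcyclodecane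
Conditions: DCC, DMAP (5 mol%), CH2Cl2, 0 °C
Reagents that add atoms: none
Why: Steglich esterification of the allylic C6 alcohol, with DMAP kept catalytic and cold to limit its reversible SN2′ addition to the acetoxymethyl acrylate.

Step 25
Reactants: 33 diene ester
Product: 34 (1R,4R,5R,6S,8S,10R)-13-acetoxy-1,10:4,5-diepoxy-8-[(2S)-2-methyloxirane-2-carbonyloxy]germacr-7(11)-en-12,6-olide (CNP0289810.2)
Conditions: second-generation Hoveyda–Grubbs catalyst (H2IMes)Cl2Ru=CH(2-iPrOC6H4) (15 mol%, in portions), toluene, 80 °C, argon sparge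
Reagents that add atoms: none
Why: Ring-closing metathesis of the C7 methylene with the acrylate methylene closes the five-membered lactone ring (O6, C12, C11, C7, C6) and forms the tetrasubstituted C7=C11 bond with loss of ethylene, a closure known for 2-substituted acrylates of 2-methylenecycloalkanols with phosphine-free N-heterocyclic-carbene ruthenium catalysts; no other alkene remains in the molecule.

**Compound list**
1 | methyl α-D-glucopyranoside | CO[C@@H]1[C@H](O)[C@@H](O)[C@H](O)[C@@H](CO)O1 | starting material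
2 | methyl 4,6-O-[(R)-4-methoxybenzylidene]-α-D-glucopyranoside | CO[C@@H]1[C@H](O)[C@@H](O)[C@@H]2O[C@H](c3ccc(OC)cc3)OC[C@H]2O1 | intermediate
3 | methyl 2-O-TBS-4,6-O-[(R)-4-methoxybenzylidene]-α-D-glucopyranoside | CO[C@@H]1[C@H](O[Si](C)(C)C(C)(C)C)[C@@H](O)[C@@H]2O[C@H](c3ccc(OC)cc3)OC[C@H]2O1 | intermediate
4 | methyl 2-O-TBS-3-O-TES-4,6-O-[(R)-4-methoxybenzylidene]-α-D-glucopyranoside | CO[C@@H]1[C@H](O[Si](C)(C)C(C)(C)C)[C@@H](O[Si](CC)(CC)CC)[C@@H]2O[C@H](c3ccc(OC)cc3)OC[C@H]2O1 | intermediate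
5 | methyl 2-O-TBS-3-O-TES-4-O-PMB-α-D-glucopyranoside | CO[C@@H]1[C@H](O[Si](C)(C)C(C)(C)C)[C@@H](O[Si](CC)(CC)CC)[C@H](OCc2ccc(OC)cc2)[C@@H](CO)O1 | intermediate
6 | methyl 6-deoxy-6-iodo-2-O-TBS-3-O-TES-4-O-PMB-α-D-glucopyranoside | CO[C@@H]1[C@H](O[Si](C)(C)C(C)(C)C)[C@@H](O[Si](CC)(CC)CC)[C@H](OCc2ccc(OC)cc2)[C@@H](CI)O1 | intermediate
7 | methyl 6-deoxy-2-O-TBS-3-O-TES-4-O-PMB-α-D-xylo-hex-5-enopyranoside | CO[C@@H]1[C@H](O[Si](C)(C)C(C)(C)C)[C@@H](O[Si](CC)(CC)CC)[C@H](OCc2ccc(OC)cc2)C(=C)O1 | intermediate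
8 | 9α-hydroxy-6α-PMB-oxy-7β-TES-oxy-8α-TBS-oxy-cyclohexan-5-one (6,7-trans, 7,8-trans, 8,9-cis) | O[C@@H]1[C@H](O[Si](C)(C)C(C)(C)C)[C@@H](O[Si](CC)(CC)CC)[C@H](OCc2ccc(OC)cc2)C(=O)C1 | intermediate
9 | 9α-methanesulfonyloxy-6α-PMB-oxy-7β-TES-oxy-8α-TBS-oxy-cyclohexan-5-one (not isolated) | CS(=O)(=O)O[C@@H]1[C@H](O[Si](C)(C)C(C)(C)C)[C@@H](O[Si](CC)(CC)CC)[C@H](OCc2ccc(OC)cc2)C(=O)C1 | intermediate
10 | 6α-PMB-oxy-7β-TES-oxy-8α-TBS-oxy-cyclohex-9-en-5-one | O=C1C=C[C@H](O[Si](C)(C)C(C)(C)C)[C@@H](O[Si](CC)(CC)CC)[C@@H]1OCc1ccc(OC)cc1 | intermediate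
11 | 10-iodo-6α-PMB-oxy-7β-TES-oxy-8α-TBS-oxy-cyclohex-9-en-5-one | O=C1C(I)=C[C@H](O[Si](C)(C)C(C)(C)C)[C@@H](O[Si](CC)(CC)CC)[C@@H]1OCc1ccc(OC)cc1 | intermediate
12 | tributyl(vinyl)stannane | C=C[Sn](CCCC)(CCCC)CCCC | starting material
13 | 10-vinyl-6α-PMB-oxy-7β-TES-oxy-8α-TBS-oxy-cyclohex-9-en-5-one | O=C1C(C=C)=C[C@H](O[Si](C)(C)C(C)(C)C)[C@@H](O[Si](CC)(CC)CC)[C@@H]1OCc1ccc(OC)cc1 | intermediate
14 | lithium 5(10)-dienolate of the 10-vinyl ketone (not isolated) | [Li+].[O-]C1=C(C=C)C[C@H](O[Si](C)(C)C(C)(C)C)[C@@H](O[Si](CC)(CC)CC)[C@@H]1OCc1ccc(OC)cc1 | intermediate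
15 | 10β-methyl-10α-vinyl-6α-PMB-oxy-7β-TES-oxy-8α-TBS-oxy-cyclohexan-5-one | O=C1[C@](C)(C=C)C[C@H](O[Si](C)(C)C(C)(C)C)[C@@H](O[Si](CC)(CC)CC)[C@@H]1OCc1ccc(OC)cc1 | intermediate
16 | isopropenylmagnesium bromide | C=C(C)[Mg]Br | starting material
17 | 5β-isopropenyl-10β-methyl-10α-vinyl-6α-PMB-oxy-7β-TES-oxy-8α-TBS-oxy-cyclohexan-5α-ol (alkenyl groups trans) | CC[Si](CC)(CC)O[C@@H]1[C@@H](O[Si](C)(C)C(C)(C)C)C[C@@](C)(C=C)[C@](O)(C(C)=C)[C@H]1OCc1ccc(OC)cc1 | intermediate
18 | potassium alkoxide of 17 (not isolated) | CC[Si](CC)(CC)O[C@@H]1[C@@H](O[Si](C)(C)C(C)(C)C)C[C@@](C)(C=C)[C@]([O-])(C(C)=C)[C@H]1OCc1ccc(OC)cc1.[K+] | intermediate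
19 | potassium (1(10)E)-4,10-dimethyl-6α-PMB-oxy-7β-TES-oxy-8α-TBS-oxy-cyclodeca-1(10),4-dien-5-olate, C3 trans to C6 (not isolated) | CC[Si](CC)(CC)O[C@@H]1[C@@H](O[Si](C)(C)C(C)(C)C)C/C(C)=C/CC/C(C)=C([O-])/[C@H]1OCc1ccc(OC)cc1.[K+] | intermediate
20 | (1(10)E)-4,10-dimethyl-6α-PMB-oxy-7β-TES-oxy-8α-TBS-oxy-cyclodeca-1(10),4-dien-5-yl trifluoromethanesulfonate, C3 trans to C6 | CC[Si](CC)(CC)O[C@@H]1[C@@H](O[Si](C)(C)C(C)(C)C)C/C(C)=C/CC/C(C)=C(OS(=O)(=O)C(F)(F)F)/[C@H]1OCc1ccc(OC)cc1 | intermediate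
21 | (1(10)E,4E)-4,10-dimethyl-6α-PMB-oxy-7β-TES-oxy-8α-TBS-oxy-cyclodeca-1(10),4-diene | CC[Si](CC)(CC)O[C@@H]1[C@@H](O[Si](C)(C)C(C)(C)C)C/C(C)=C/CC/C(C)=C/[C@H]1OCc1ccc(OC)cc1 | intermediate
22 | (1R,10R,4R,5R)-1,10:4,5-diepoxy-4,10-dimethyl-6α-PMB-oxy-7β-TES-oxy-8α-TBS-oxy-cyclodecane | CC[Si](CC)(CC)O[C@@H]1[C@@H](O[Si](C)(C)C(C)(C)C)C[C@@]2(C)O[C@@H]2CC[C@@]3(C)O[C@@H]3[C@H]1OCc1ccc(OC)cc1 | intermediate
23 | 1β,10α:4α,5β-diepoxy-6α-PMB-oxy-8α-TBS-oxy-4,10-dimethylcyclodecan-7β-ol | O[C@@H]1[C@@H](O[Si](C)(C)C(C)(C)C)C[C@@]2(C)O[C@@H]2CC[C@@]3(C)O[C@@H]3[C@H]1OCc1ccc(OC)cc1 | intermediate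
24 | 1β,10α:4α,5β-diepoxy-6α-PMB-oxy-8α-TBS-oxy-4,10-dimethylcyclodecan-7-one | O=C1[C@@H](O[Si](C)(C)C(C)(C)C)C[C@@]2(C)O[C@@H]2CC[C@@]3(C)O[C@@H]3[C@H]1OCc1ccc(OC)cc1 | intermediate
25 | 1β,10α:4α,5β-diepoxy-7-methylene-6α-PMB-oxy-8α-TBS-oxy-4,10-dimethylcyclodecane | C=C1[C@@H](O[Si](C)(C)C(C)(C)C)C[C@@]2(C)O[C@@H]2CC[C@@]3(C)O[C@@H]3[C@H]1OCc1ccc(OC)cc1 | intermediate
26 | 1β,10α:4α,5β-diepoxy-7-methylene-6α-PMB-oxy-4,10-dimethylcyclodecan-8α-ol | C=C1[C@@H](O)C[C@@]2(C)O[C@@H]2CC[C@@]3(C)O[C@@H]3[C@H]1OCc1ccc(OC)cc1 | intermediate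
27 | methyl (S)-2-methylglycidate | COC(=O)[C@]1(C)CO1 | starting material
28 | (S)-2-methylglycidic acid | OC(=O)[C@]1(C)CO1 | intermediate
29 | 8α-[(S)-2-methyloxirane-2-carbonyloxy]-1β,10α:4α,5β-diepoxy-7-methylene-6α-PMB-oxy-4,10-dimethylcyclodecane | C=C1[C@@H](OC(=O)[C@]2(C)CO2)C[C@@]2(C)O[C@@H]2CC[C@@]3(C)O[C@@H]3[C@H]1OCc1ccc(OC)cc1 | intermediate
30 | 8α-[(S)-2-methyloxirane-2-carbonyloxy]-1β,10α:4α,5β-diepoxy-7-methylene-4,10-dimethylcyclodecan-6α-ol | C=C1[C@@H](OC(=O)[C@]2(C)CO2)C[C@@]2(C)O[C@@H]2CC[C@@]3(C)O[C@@H]3[C@H]1O | intermediate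
31 | 2-(bromomethyl)acrylic acid | OC(=O)C(=C)CBr | starting material
32 | 2-(acetoxymethyl)acrylic acid | CC(=O)OCC(=C)C(=O)O | intermediate
33 | 6α-[2-(acetoxymethyl)acryloyloxy]-8α-[(S)-2-methyloxirane-2-carbonyloxy]-1β,10α:4α,5β-diepoxy-7-methylene-4,10-dimethylcyclodecane | C=C1[C@@H](OC(=O)[C@]2(C)CO2)C[C@@]2(C)O[C@@H]2CC[C@@]3(C)O[C@@H]3[C@H]1OC(=O)C(=C)COC(C)=O | intermediate
34 | (1R,4R,5R,6S,8S,10R)-13-acetoxy-1,10:4,5-diepoxy-8-[(2S)-2-methyloxirane-2-carbonyloxy]germacr-7(11)-en-12,6-olide | CC(=O)OCC1=C2[C@@H](OC(=O)[C@]3(C)CO3)C[C@@]3(C)O[C@@H]3CC[C@@]3(C)O[C@@H]3[C@H]2OC1=O | target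

**Step count**
Total: 25 steps. Longest linear sequence: 23 steps (steps 1–19, 21, 22, 24, 25, from methyl α-D-glucopyranoside); steps 20 and 23 are one-step side preparations.

**Steps most likely to fail**

Step 25. The metathesis may stall: the ruthenium alkylidene formed on one hindered 1,1-disubstituted alkene may not turn over to the tetrasubstituted, electron-poor alkene before the catalyst decomposes at 80 °C. The fallback makes C7=C11 by carbonyl olefination instead and sets out from ketone 24. DDQ at pH 7 removes the PMB group and gives the 6α-hydroxy-7-ketone F1. DCC coupling with bromo(diethoxyphosphoryl)acetic acid gives the phosphonoacetate F2. LiCl and iPr2NEt in MeCN (Masamune–Roush conditions) close the ring by intramolecular Horner–Wadsworth–Emmons olefination to the 11-bromobutenolide F3. Stille coupling with Bu3SnCH2OH (Pd(PPh3)4, dioxane, 80 °C) gives the 13-hydroxybutenolide F4, and Ac2O/pyridine gives the 13-acetate F5. Pyridine-buffered HF·pyridine frees the 8α-alcohol F6, and Steglich esterification with acid 28 comes back to the route at target 34.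

Step 12. Facial selectivity may be poor or reversed: the nucleophile may enter on the α-face, anti to the axial C10 methyl group, which would place the two alkenyl groups cis and spoil the E,E outcome of step 13.

Step 18. The epoxides may open at titanium, or the ketone may enolise toward C6 and open the 4,5-epoxide by β-elimination during the slow methylenation of the hindered carbonyl. The fallback changes the order so that no epoxide is present and sets out from diene 21. Buffered HF·pyridine gives the diene 7β-alcohol F7, Dess–Martin oxidation gives the diene 7-ketone F8, and Cp2TiMe2 (or Ph3P=CH2) gives the 7-methylene triene F9. mCPBA (2.1 equiv, NaHCO3, 0 °C) should then epoxidise the two electron-rich trisubstituted ring alkenes in preference to the 1,1-disubstituted methylene flanked by two C–O bonds, and comes back to the route at 25.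

**Further compounds**
F1 | step 25 | 1β,10α:4α,5β-diepoxy-6α-hydroxy-8α-TBS-oxy-4,10-dimethylcyclodecan-7-one | O=C1[C@@H](O[Si](C)(C)C(C)(C)C)C[C@@]2(C)O[C@@H]2CC[C@@]3(C)O[C@@H]3[C@H]1O
F2 | step 25 | 6α-O-[bromo(diethoxyphosphoryl)acetyl] ester of F1 (CHBr epimers) | O=C1[C@@H](O[Si](C)(C)C(C)(C)C)C[C@@]2(C)O[C@@H]2CC[C@@]3(C)O[C@@H]3[C@H]1OC(=O)C(Br)P(=O)(OCC)OCC
F3 | step 25 | 11-bromo-1β,10α:4α,5β-diepoxy-8α-TBS-oxy-13-norgermacr-7(11)-en-12,6α-olide | BrC1=C2[C@@H](O[Si](C)(C)C(C)(C)C)C[C@@]3(C)O[C@@H]3CC[C@@]3(C)O[C@@H]3[C@H]2OC1=O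
F4 | step 25 | 13-hydroxy-1β,10α:4α,5β-diepoxy-8α-TBS-oxy-germacr-7(11)-en-12,6α-olide | OCC1=C2[C@@H](O[Si](C)(C)C(C)(C)C)C[C@@]3(C)O[C@@H]3CC[C@@]3(C)O[C@@H]3[C@H]2OC1=O
F5 | step 25 | 13-acetoxy-1β,10α:4α,5β-diepoxy-8α-TBS-oxy-germacr-7(11)-en-12,6α-olide | CC(=O)OCC1=C2[C@@H](O[Si](C)(C)C(C)(C)C)C[C@@]3(C)O[C@@H]3CC[C@@]3(C)O[C@@H]3[C@H]2OC1=O
F6 | step 25 | 13-acetoxy-1β,10α:4α,5β-diepoxy-8α-hydroxygermacr-7(11)-en-12,6α-olide | CC(=O)OCC1=C2[C@@H](O)C[C@@]3(C)O[C@@H]3CC[C@@]3(C)O[C@@H]3[C@H]2OC1=O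
F7 | step 18 | (1(10)E,4E)-4,10-dimethyl-6α-PMB-oxy-8α-TBS-oxy-cyclodeca-1(10),4-dien-7β-ol | O[C@@H]1[C@@H](O[Si](C)(C)C(C)(C)C)C/C(C)=C/CC/C(C)=C/[C@H]1OCc1ccc(OC)cc1
F8 | step 18 | (1(10)E,4E)-4,10-dimethyl-6α-PMB-oxy-8α-TBS-oxy-cyclodeca-1(10),4-dien-7-one | O=C1[C@@H](O[Si](C)(C)C(C)(C)C)C/C(C)=C/CC/C(C)=C/[C@H]1OCc1ccc(OC)cc1
F9 | step 18 | (1(10)E,4E)-4,10-dimethyl-7-methylene-6α-PMB-oxy-8α-TBS-oxy-cyclodeca-1(10),4-diene | C=C1[C@@H](O[Si](C)(C)C(C)(C)C)C/C(C)=C/CC/C(C)=C/[C@H]1OCc1ccc(OC)cc1
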